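**Retrosynthetic overview**

1. The target is (2R,3R)-pinobanksin 3-O-[(2R)-2-methylbutanoate]; the last disconnections are the two phenol benzyl ethers and the C3 ester (Steglich esterification with (R)-2-methylbutanoic acid).
2. Ring C is the only ring that is built (rings A and B are bought). It is closed at C3–C4 by a chiral-carbene-catalysed crossed benzoin cyclisation of a racemic aryl-ether keto-aldehyde, run as a dynamic kinetic resolution that fixes C2.
3. Enabling feature: C3–C4 is an acyloin whose carbonyl carbon C4 is bonded directly to ring A, so C4 can arrive as an aryl aldehyde (the acyl-anion donor). Its neighbour C2 carries H, the ring-C oxygen O1 and phenyl ring B, so at the C3-ketone level C2–H is acidic and the two enantiomers interconvert.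
4. A CO2Et group on C3 makes C3 a non-donor ketone (α-keto ester) in the key step; it is removed afterwards by saponification and decarboxylation, which also settles C3 as trans to C2.
5. The cyclisation precursor comes in one step (O1–C2 ether bond) from 2,4-bis(benzyloxy)-6-hydroxybenzaldehyde and ethyl 3-bromo-2-oxo-3-phenylpropanoate.

Key step: step 3

Assumption: the 2-methylbutanoyl centre is taken as R, as drawn in the SMILES; the sense of induction of the triazolium salt in step 3 has to be confirmed in a trial, and its mirror-image salt is used instead if the 2S series should form.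

**Route**

Step 1
Reactants: 1 2,4,6-trihydroxybenzaldehyde
Product: 2 2,4-bis(benzyloxy)-6-hydroxybenzaldehyde
Conditions: BnBr (2.1 equiv), K2CO3 (2.2 equiv), DMF, 0 °C → rt
Reagents that add atoms: benzyl bromide, BrCc1ccccc1
Why: Williamson ether synthesis: the 4-hydroxyl and one ortho hydroxyl are benzylated, while the second ortho hydroxyl stays free because it is tied up in a hydrogen bond to the formyl oxygen and is the least nucleophilic; no stereocentre is formed.

Step 2
Reactants: 2 2,4-bis(benzyloxy)-6-hydroxybenzaldehyde; 3 ethyl 3-bromo-2-oxo-3-phenylpropanoate (racemic)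
Product: 4 ethyl 3-[3,5-bis(benzyloxy)-2-formylphenoxy]-2-oxo-3-phenylpropanoate (racemic)
Conditions: K2CO3 (1.5 equiv), acetone, 0 °C → rt; dilute acid work-up
Reagents that add atoms: none
Why: Williamson-type SN2 substitution of the doubly activated (benzylic and α-keto) bromide by the phenoxide of 2 forms the O1–C2 bond; C2 is formed racemic on purpose, because it is equilibrated and then fixed in step 3.

Step 3
Reactants: 4 ethyl 3-[3,5-bis(benzyloxy)-2-formylphenoxy]-2-oxo-3-phenylpropanoate (racemic)
Product: 6 ethyl (2R,3R)-5,7-bis(benzyloxy)-3-hydroxy-4-oxo-2-phenyl-3,4-dihydro-2H-chromene-3-carboxylate, via enol tautomer 5 (not isolated)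
Conditions: (5aR,10bS)-2-(pentafluorophenyl)-5a,10b-dihydro-4H,6H-indeno[2,1-b][1,2,4]triazolo[4,3-d][1,4]oxazin-2-ium tetrafluoroborate (15 mol %), i-Pr2NEt (30 mol %), toluene, rt, under argon
Reagents that add atoms: none
Why: The triazolylidene released by the base adds to the formyl carbon (future C4), proton transfer gives the catalyst-bound enaminol (acyl-anion equivalent), this carbon attacks the ketone carbonyl of the α-keto ester (future C3), and proton transfer with loss of the carbene leaves the tertiary acyloin. The closest known reaction type is the chiral-triazolium-catalysed intramolecular crossed aldehyde–ketone benzoin reaction of 2-(2-oxoalkoxy)benzaldehydes to 3-hydroxychroman-4-ones, together with benzoin reactions of α-keto esters run as dynamic kinetic resolutions at a base-labile neighbouring stereocentre. Ring C is closed in the 6-exo-trig mode by the C3–C4 bond. C2 is controlled by dynamic kinetic resolution: the enantiomers of 4 interconvert through enol 5 under the amine base and the catalyst should select the one that leads to 2R; C3 is controlled by the face of the ketone that the catalyst-bound nucleophile reaches when the 2-phenyl group sits pseudo-equatorial (hydroxyl trans to phenyl), and its configuration is not critical because C3 is planarised in step 4. The step needs chemoselectivity for a single acyl-anion donor and fast enantiomer exchange, and the substrate secures both: only the formyl group can become the nucleophile because its partner carbonyl is a ketone, so no elimination or homo-coupling path opens on that side, and the C2–H bond, flanked by the aryloxy oxygen, the phenyl ring and the keto ester, should exchange faster than the ring closes. The competing aldol attack of the C2 enolate on the formyl group is reversible and leads to a congested quaternary five-membered adduct, whereas the benzoin closure should be effectively irreversible under these conditions.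

Step 4
Reactants: 6 ethyl (2R,3R)-5,7-bis(benzyloxy)-3-hydroxy-4-oxo-2-phenyl-3,4-dihydro-2H-chromene-3-carboxylate
Product: 9 (2R,3R)-5,7-bis(benzyloxy)-3-hydroxy-2-phenyl-2,3-dihydro-4H-chromen-4-one, via β-keto acid 7 (not isolated), via enediol 8 (not isolated)
Conditions: LiOH·H2O (3 equiv), THF/H2O (3:1), 0 °C; then 1 M HCl to pH 2, 0 → 40 °C, under argon
Reagents that add atoms: none
Why: Ester saponification followed by decarboxylation of β-keto acid 7 removes the activating group; C3 is re-formed by ketonisation of enediol 8 and acid-catalysed equilibration, which should settle on the 2,3-trans isomer with phenyl and hydroxyl both equatorial, while C2 is untouched because the mixture is acidified before warming, so that no enolate is formed that could open ring C.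

Step 5
Reactants: 9 (2R,3R)-5,7-bis(benzyloxy)-3-hydroxy-2-phenyl-2,3-dihydro-4H-chromen-4-one; 10 (2R)-2-methylbutanoic acid
Product: 11 (2R,3R)-5,7-bis(benzyloxy)-4-oxo-2-phenyl-3,4-dihydro-2H-chromen-3-yl (2R)-2-methylbutanoate
Conditions: DCC (1.3 equiv), DMAP (0.1 equiv), CH2Cl2, 0 °C → rt
Reagents that add atoms: none
Why: Steglich esterification of the secondary 3-hydroxyl, the only free hydroxyl group; acylation on oxygen leaves C2 and C3 unchanged, and the α-centre of the acid carries no heteroatom that would favour ketene formation or enolisation.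

Step 6
Reactants: 11 (2R,3R)-5,7-bis(benzyloxy)-4-oxo-2-phenyl-3,4-dihydro-2H-chromen-3-yl (2R)-2-methylbutanoate
Product: 12 (2R,3R)-5,7-dihydroxy-4-oxo-2-phenyl-3,4-dihydro-2H-chromen-3-yl (2R)-2-methylbutanoate
Conditions: H2 (1 atm), 10% Pd/C, EtOAc, rt
Reagents that add atoms: none
Why: Hydrogenolysis of the two aryl benzyl ethers under neutral conditions, which should leave the aliphatic ester, the ketone and all three stereocentres untouched.

**Compound list**

1 | 2,4,6-trihydroxybenzaldehyde | O=Cc1c(O)cc(O)cc1O | starting material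
2 | 2,4-bis(benzyloxy)-6-hydroxybenzaldehyde | O=Cc1c(O)cc(OCc2ccccc2)cc1OCc1ccccc1 | intermediate
3 | ethyl 3-bromo-2-oxo-3-phenylpropanoate (racemic, commercial) | CCOC(=O)C(=O)C(Br)c1ccccc1 | starting material
4 | ethyl 3-[3,5-bis(benzyloxy)-2-formylphenoxy]-2-oxo-3-phenylpropanoate (racemic) | CCOC(=O)C(=O)C(Oc1cc(OCc2ccccc2)cc(OCc2ccccc2)c1C=O)c1ccccc1 | intermediate
5 | enol tautomer of 4, ethyl 3-[3,5-bis(benzyloxy)-2-formylphenoxy]-2-hydroxy-3-phenylprop-2-enoate (either double-bond geometry; not isolated) | CCOC(=O)C(O)=C(Oc1cc(OCc2ccccc2)cc(OCc2ccccc2)c1C=O)c1ccccc1 | intermediate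
6 | ethyl (2R,3R)-5,7-bis(benzyloxy)-3-hydroxy-4-oxo-2-phenyl-3,4-dihydro-2H-chromene-3-carboxylate (3-OH trans to 2-phenyl) | O[C@@]1(C(=O)OCC)C(=O)c2c(OCc3ccccc3)cc(OCc3ccccc3)cc2O[C@@H]1c1ccccc1 | intermediate
7 | (2R,3R)-5,7-bis(benzyloxy)-3-hydroxy-4-oxo-2-phenyl-3,4-dihydro-2H-chromene-3-carboxylic acid (not isolated) | O[C@@]1(C(=O)O)C(=O)c2c(OCc3ccccc3)cc(OCc3ccccc3)cc2O[C@@H]1c1ccccc1 | intermediate
8 | (2R)-5,7-bis(benzyloxy)-2-phenyl-2H-chromene-3,4-diol (enediol; not isolated) | OC1=C(O)c2c(OCc3ccccc3)cc(OCc3ccccc3)cc2O[C@@H]1c1ccccc1 | intermediate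
9 | (2R,3R)-5,7-bis(benzyloxy)-3-hydroxy-2-phenyl-2,3-dihydro-4H-chromen-4-one | O[C@H]1C(=O)c2c(OCc3ccccc3)cc(OCc3ccccc3)cc2O[C@@H]1c1ccccc1 | intermediate
10 | (2R)-2-methylbutanoic acid | CC[C@@H](C)C(=O)O | starting material
11 | (2R,3R)-5,7-bis(benzyloxy)-4-oxo-2-phenyl-3,4-dihydro-2H-chromen-3-yl (2R)-2-methylbutanoate | CC[C@@H](C)C(=O)O[C@H]1C(=O)c2c(OCc3ccccc3)cc(OCc3ccccc3)cc2O[C@@H]1c1ccccc1 | intermediate
12 | (2R,3R)-5,7-dihydroxy-4-oxo-2-phenyl-3,4-dihydro-2H-chromen-3-yl (2R)-2-methylbutanoate | CC[C@@H](C)C(=O)O[C@H]1C(=O)c2c(O)cc(O)cc2O[C@@H]1c1ccccc1 | target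

**Step count**

Total: 6 steps. Longest linear sequence: 6 steps (1 → 2 → 4 → 6 → 9 → 11 → 12); compounds 3 and 10 are bought.

**Steps most likely to fail**

Step 3 (highest risk). The formyl group is flanked by two ortho oxygen substituents and sits on an electron-rich ring, so the carbene may add and form the acyl-anion equivalent only slowly. Base-mediated aldol closure of the C2 enolate onto the aldehyde could then take over, or incomplete enantiomer exchange could erode the enantioselectivity. The fallback sets out from 2 and comes back at 9, and sets C2 by a separate asymmetric step while still closing ring C at C3–C4. The sodium phenoxide of 2 would undergo [Ir(cod)Cl]2/chiral phosphoramidite-catalysed asymmetric allylic etherification with cinnamyl methyl carbonate (ligand antipode chosen for the S ether) to give 2,4-bis(benzyloxy)-6-{[(1S)-1-phenylprop-2-en-1-yl]oxy}benzaldehyde F1. Wittig methylenation (Ph3P=CH2, THF) would give 1,5-bis(benzyloxy)-2-ethenyl-3-{[(1S)-1-phenylprop-2-en-1-yl]oxy}benzene F2. Ring-closing metathesis with the second-generation Grubbs catalyst (CH2Cl2, 40 °C) would give (2S)-5,7-bis(benzyloxy)-2-phenyl-2H-chromene F3. Dihydroxylation with OsO4 (cat.)/NMO on the face opposite to the phenyl group would give (2R,3S,4S)-5,7-bis(benzyloxy)-2-phenyl-3,4-dihydro-2H-chromene-3,4-diol F4. Oxidation of the benzylic 4-hydroxyl with MnO2 (CH2Cl2, rt) would then deliver 9.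

Step 4. Hydroxide may attack the ring ketone and open ring C by retro-Claisen cleavage, the tertiary alkoxide may undergo α-ketol rearrangement, or decarboxylation may start while the mixture is still basic, which would open ring C by β-elimination of the phenoxide and erode C2. The fallback sets out from 2 and comes back at 7; it replaces the ethyl ester by an allyl ester that is removed without base. Phenylpyruvic acid would be esterified (allyl alcohol, TsOH cat., toluene, azeotropic removal of water) to prop-2-en-1-yl 2-oxo-3-phenylpropanoate F5 and brominated (CuBr2, EtOAc, reflux) to prop-2-en-1-yl 3-bromo-2-oxo-3-phenylpropanoate F6. Alkylation of 2 under the conditions of step 2 would give prop-2-en-1-yl 3-[3,5-bis(benzyloxy)-2-formylphenoxy]-2-oxo-3-phenylpropanoate F7, and the cyclisation of step 3 would give prop-2-en-1-yl (2R,3R)-5,7-bis(benzyloxy)-3-hydroxy-4-oxo-2-phenyl-3,4-dihydro-2H-chromene-3-carboxylate F8. Pd(PPh3)4 (cat.) with morpholine in THF at rt would transfer the allyl group to the amine and release acid 7, which loses CO2 to give 9 as in step 4.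

Step 2. Under carbonate the very acidic product is deprotonated and may attack its own formyl group (aldol closure to benzofuran-type by-products), and the α-bromo keto ester may decompose under base. The fallback sets out from 2 and comes back at 4, and forms the O1–C2 bond without base. Ethyl 2-oxo-3-phenylpropanoate would be converted by diazo transfer (4-acetamidobenzenesulfonyl azide, DBU, MeCN, 0 °C) into ethyl 3-diazo-2-oxo-3-phenylpropanoate F9. Its Rh2(OAc)4-catalysed decomposition in CH2Cl2 in the presence of 2 would give 4 by carbenoid insertion into the phenolic O–H bond.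

**Further compounds**

F1 | step 3 | 2,4-bis(benzyloxy)-6-{[(1S)-1-phenylprop-2-en-1-yl]oxy}benzaldehyde | O=Cc1c(O[C@@H](C=C)c2ccccc2)cc(OCc2ccccc2)cc1OCc1ccccc1
F2 | step 3 | 1,5-bis(benzyloxy)-2-ethenyl-3-{[(1S)-1-phenylprop-2-en-1-yl]oxy}benzene | C=Cc1c(O[C@@H](C=C)c2ccccc2)cc(OCc2ccccc2)cc1OCc1ccccc1
F3 | step 3 | (2S)-5,7-bis(benzyloxy)-2-phenyl-2H-chromene | C1=Cc2c(OCc3ccccc3)cc(OCc3ccccc3)cc2O[C@@H]1c1ccccc1
F4 | step 3 | (2R,3S,4S)-5,7-bis(benzyloxy)-2-phenyl-3,4-dihydro-2H-chromene-3,4-diol | O[C@H]1[C@@H](O)c2c(OCc3ccccc3)cc(OCc3ccccc3)cc2O[C@@H]1c1ccccc1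
F5 | step 4 | prop-2-en-1-yl 2-oxo-3-phenylpropanoate | C=CCOC(=O)C(=O)Cc1ccccc1
F6 | step 4 | prop-2-en-1-yl 3-bromo-2-oxo-3-phenylpropanoate (racemic) | C=CCOC(=O)C(=O)C(Br)c1ccccc1
F7 | step 4 | prop-2-en-1-yl 3-[3,5-bis(benzyloxy)-2-formylphenoxy]-2-oxo-3-phenylpropanoate (racemic) | C=CCOC(=O)C(=O)C(Oc1cc(OCc2ccccc2)cc(OCc2ccccc2)c1C=O)c1ccccc1
F8 | step 4 | prop-2-en-1-yl (2R,3R)-5,7-bis(benzyloxy)-3-hydroxy-4-oxo-2-phenyl-3,4-dihydro-2H-chromene-3-carboxylate | O[C@@]1(C(=O)OCC=C)C(=O)c2c(OCc3ccccc3)cc(OCc3ccccc3)cc2O[C@@H]1c1ccccc1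
F9 | step 2 | ethyl 3-diazo-2-oxo-3-phenylpropanoate | CCOC(=O)C(=O)C(=[N+]=[N-])c1ccccc1
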